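**Plan**

- Numbering: C1 is the oxirane carbon carrying C7H2OBz, C2 = CHOBz, C3 = CHOH, C4=C5, C6 = oxirane CH; β is the face of the C2 oxygen, α the opposite face. The carbocycle C1–C6, with oxygens on the neighbouring C2 and C3, one C4=C5 double bond left and a one-carbon branch on C1, is a benzene ring at a lower oxidation level, which is what lets an arene dioxygenase open the synthesis.
- Retrosynthetic cuts, in order: the temporary C3 ester, the oxirane C1–O and C6–O bonds (back to a C1=C6/C4=C5 diene), the C3–O bond (inversion), the benzoate acyl–O bonds, the C1–C7 bond, and last the C2–O and C3–O bonds, which leaves bromobenzene.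
- Forward: the six-membered ring is present from the start. The enzyme adds both oxygens, O3 is silylated, C7 is coupled on at the C–Br carbon, O7 and O2 are benzoylated, C3 is unmasked and inverted, and the oxirane (the only ring made) is closed by peracid before the last deprotection.
- Stereochemistry: C2 comes directly from the enzyme. C3 is set cis by the enzyme and then inverted by a Mitsunobu reaction. C1 and C6 arise from peracid attack anti to the C2 benzoate.

Key step: step 1

Remark: the enzymatic C3–O bond serves as the cis reference and is replaced with inversion in step 6; the C2–O bond is kept to the end.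

**Route**

Step 1
Reactants: 1 bromobenzene
Product: 2 (1S,2S)-3-bromocyclohexa-3,5-diene-1,2-diol
Conditions: E. coli JM109(pDTG601) whole cells (toluene dioxygenase), air, glucose feed, IPTG, pH 7, 30–35 °C; EtOAc extraction
Reagents that add atoms: dioxygen, O=O
Why: Electrons from cellular NADH pass through the reductase and ferredoxin to the Rieske iron–sulfur cluster and on to the mononuclear non-haem iron, where dioxygen is reduced to an iron-bound peroxide that delivers both oxygen atoms to one face of the C2–C3 π bond of bound bromobenzene, so that the C2–O and C3–O bonds form suprafacially and the ring is dearomatised to the cis-diol. The closest known reaction type is the whole-cell cis-dihydroxylation of halobenzenes and other monosubstituted benzenes by toluene dioxygenase. No ring is closed; the carbocycle is kept and only loses its aromaticity. Both new stereocenters (C2 and C3, each S in 2) are fixed by the active-site pocket, which docks the bromine so that a single face of the 2,3-bond faces the iron-bound oxygen. The step needs site selectivity (2,3 and not 3,4 or ipso,ortho attack), one enantiomer and no further oxidation; the single bromo substituent gives the size difference that the pocket reads, and the host carries no cis-diol dehydrogenase, so 2 is not rearomatised to the catechol.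

Step 2
Reactants: 2 (1S,2S)-3-bromocyclohexa-3,5-diene-1,2-diol
Product: 3 (1S,6S)-2-bromo-6-{[(2,3-dimethylbutan-2-yl)dimethylsilyl]oxy}cyclohexa-2,4-dien-1-ol (O3 thexyldimethylsilyl ether of 2)
Conditions: thexyldimethylsilyl chloride (1.05 equiv), imidazole, DMF, −10 °C
Reagents that add atoms: thexyldimethylsilyl chloride, CC(C)C(C)(C)[Si](C)(C)Cl
Why: Silyl ether formation under steric control: the bulky chlorosilane should react at the C3 hydroxyl, flanked by a vinylic CH, and not at the C2 hydroxyl beside the C–Br carbon, so the two enzyme-derived oxygens become distinguishable without a stereocenter being touched.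

Step 3
Reactants: 3 (1S,6S)-2-bromo-6-{[(2,3-dimethylbutan-2-yl)dimethylsilyl]oxy}cyclohexa-2,4-dien-1-ol; 4 (tributylstannyl)methanol
Product: 5 (1R,6S)-2-(hydroxymethyl)-6-{[(2,3-dimethylbutan-2-yl)dimethylsilyl]oxy}cyclohexa-2,4-dien-1-ol
Conditions: Pd(PPh3)4 (5 mol%), 1,4-dioxane, degassed, 80 °C
Reagents that add atoms: (tributylstannyl)methanol (4), CCCC[Sn](CCCC)(CCCC)CO
Why: Migita–Kosugi–Stille coupling: zerovalent palladium inserts into the vinylic C1–Br bond, the hydroxymethyl group is transferred from tin and reductive elimination forms the C1–C7 bond, while the free C2 hydroxyl and the silyl ether are inert and no allylic ester is yet present that palladium could ionise.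

Step 4
Reactants: 5 (1R,6S)-2-(hydroxymethyl)-6-{[(2,3-dimethylbutan-2-yl)dimethylsilyl]oxy}cyclohexa-2,4-dien-1-ol; 6 benzoyl chloride
Product: 7 [(5S,6R)-6-(benzoyloxy)-5-{[(2,3-dimethylbutan-2-yl)dimethylsilyl]oxy}cyclohexa-1,3-dien-1-yl]methyl benzoate
Conditions: BzCl (2.5 equiv), pyridine, DMAP (cat.), CH2Cl2, 0 °C to rt
Reagents that add atoms: benzoyl chloride (6), O=C(Cl)c1ccccc1
Why: DMAP-catalysed acylation with an acid chloride: the primary C7 and the secondary C2 hydroxyl are both esterified at oxygen in one operation, so C2 keeps the configuration given by the enzyme.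

Step 5
Reactants: 7 [(5S,6R)-6-(benzoyloxy)-5-{[(2,3-dimethylbutan-2-yl)dimethylsilyl]oxy}cyclohexa-1,3-dien-1-yl]methyl benzoate
Product: 8 [(5S,6R)-6-(benzoyloxy)-5-hydroxycyclohexa-1,3-dien-1-yl]methyl benzoate
Conditions: HF·pyridine, pyridine, THF, 0 °C to rt
Reagents that add atoms: none
Why: Fluoride-induced Si–O cleavage in a pyridine-buffered, weakly acidic medium, chosen because basic fluoride would promote a 1,2-benzoyl shift from O2 to the cis O3, whereas the benzoates and the diene should tolerate buffered HF.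

Step 6
Reactants: 8 [(5S,6R)-6-(benzoyloxy)-5-hydroxycyclohexa-1,3-dien-1-yl]methyl benzoate; 9 chloroacetic acid
Product: 11 [(5R,6R)-6-(benzoyloxy)-5-(chloroacetoxy)cyclohexa-1,3-dien-1-yl]methyl benzoate, via alkoxyphosphonium chloroacetate 10 (not isolated)
Conditions: PPh3, DIAD (added last), THF/toluene, −20 to 0 °C
Reagents that add atoms: chloroacetic acid (9), OC(=O)CCl
Why: Mitsunobu inversion: the C3 hydroxyl is converted into alkoxyphosphonium ion 10 and displaced from the α face by chloroacetate in an SN2 reaction, which sets C3 as in the target (trans to O2); the cis C2 benzoate cannot act as a neighbouring group, and the weakly basic carboxylate and the low temperature are meant to keep elimination to the arene behind substitution.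

Step 7
Reactants: 11 [(5R,6R)-6-(benzoyloxy)-5-(chloroacetoxy)cyclohexa-1,3-dien-1-yl]methyl benzoate
Product: 12 [(1S,2S,3R,6S)-2-(benzoyloxy)-3-(chloroacetoxy)-7-oxabicyclo[4.1.0]hept-4-en-1-yl]methyl benzoate
Conditions: mCPBA (1.2 equiv), NaHCO3 buffer, CH2Cl2, 0 °C to rt
Reagents that add atoms: mCPBA (3-chloroperoxybenzoic acid), OOC(=O)c1cccc(Cl)c1
Why: Prilezhaev epoxidation: the peracid should choose the trisubstituted C1=C6 bond over C4=C5, which is only disubstituted and is further deactivated by the allylic chloroacetate, and should approach anti to the neighbouring allylic C2 benzoate, so that C1 and C6 are set together with the oxirane oxygen on the α face, cis to O3 as in the target.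

Step 8
Reactants: 12 [(1S,2S,3R,6S)-2-(benzoyloxy)-3-(chloroacetoxy)-7-oxabicyclo[4.1.0]hept-4-en-1-yl]methyl benzoate
Product: 14 [(1S,2S,3R,6S)-2-(benzoyloxy)-3-hydroxy-7-oxabicyclo[4.1.0]hept-4-en-1-yl]methyl benzoate (CNP0285759.2), via quaternary ammonioacetate ester 13 (not isolated)
Conditions: DABCO (3 equiv), EtOH, rt
Reagents that add atoms: none
Why: Selective dechloroacetylation: DABCO displaces chloride (Menshutkin reaction) to give ammonium ester 13, whose acyl group is activated enough for ethanolysis at room temperature, which frees the C3 hydroxyl without breaking a C–O bond at a stereocenter and should leave the two benzoates and the oxirane untouched.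

**Compound list**

1 | bromobenzene | Brc1ccccc1 | starting material
2 | (1S,2S)-3-bromocyclohexa-3,5-diene-1,2-diol | BrC1=CC=C[C@H](O)[C@@H]1O | intermediate
3 | (1S,6S)-2-bromo-6-{[(2,3-dimethylbutan-2-yl)dimethylsilyl]oxy}cyclohexa-2,4-dien-1-ol | BrC1=CC=C[C@H](O[Si](C)(C)C(C)(C)C(C)C)[C@@H]1O | intermediate
4 | (tributylstannyl)methanol | CCCC[Sn](CCCC)(CCCC)CO | starting material
5 | (1R,6S)-2-(hydroxymethyl)-6-{[(2,3-dimethylbutan-2-yl)dimethylsilyl]oxy}cyclohexa-2,4-dien-1-ol | OCC1=CC=C[C@H](O[Si](C)(C)C(C)(C)C(C)C)[C@@H]1O | intermediate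
6 | benzoyl chloride | O=C(Cl)c1ccccc1 | starting material
7 | [(5S,6R)-6-(benzoyloxy)-5-{[(2,3-dimethylbutan-2-yl)dimethylsilyl]oxy}cyclohexa-1,3-dien-1-yl]methyl benzoate | O=C(OCC1=CC=C[C@H](O[Si](C)(C)C(C)(C)C(C)C)[C@@H]1OC(=O)c1ccccc1)c1ccccc1 | intermediate
8 | [(5S,6R)-6-(benzoyloxy)-5-hydroxycyclohexa-1,3-dien-1-yl]methyl benzoate (O2 and O3 cis) | O=C(OCC1=CC=C[C@H](O)[C@@H]1OC(=O)c1ccccc1)c1ccccc1 | intermediate
9 | chloroacetic acid | OC(=O)CCl | starting material
10 | alkoxyphosphonium chloroacetate: the O3–PPh3 cation of 8 with chloroacetate as counter-ion | O=C(OCC1=CC=C[C@H](O[P+](c2ccccc2)(c2ccccc2)c2ccccc2)[C@@H]1OC(=O)c1ccccc1)c1ccccc1.[O-]C(=O)CCl | intermediate (not isolated)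
11 | [(5R,6R)-6-(benzoyloxy)-5-(chloroacetoxy)cyclohexa-1,3-dien-1-yl]methyl benzoate (O2 and O3 trans) | O=C(OCC1=CC=C[C@@H](OC(=O)CCl)[C@@H]1OC(=O)c1ccccc1)c1ccccc1 | intermediate
12 | [(1S,2S,3R,6S)-2-(benzoyloxy)-3-(chloroacetoxy)-7-oxabicyclo[4.1.0]hept-4-en-1-yl]methyl benzoate | O=C(OC[C@]12O[C@H]1C=C[C@@H](OC(=O)CCl)[C@@H]2OC(=O)c1ccccc1)c1ccccc1 | intermediate
13 | quaternary ammonioacetate ester: the O3 ester of 12 in which chloride is replaced by N-bound DABCO, chloride salt | O=C(OC[C@]12O[C@H]1C=C[C@@H](OC(=O)C[N+]34CCN(CC3)CC4)[C@@H]2OC(=O)c1ccccc1)c1ccccc1.[Cl-] | intermediate (not isolated)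
14 | [(1S,2S,3R,6S)-2-(benzoyloxy)-3-hydroxy-7-oxabicyclo[4.1.0]hept-4-en-1-yl]methyl benzoate | O=C(OC[C@]12O[C@H]1C=C[C@@H](O)[C@@H]2OC(=O)c1ccccc1)c1ccccc1 | target

**Step count**

Total: 8 steps. Longest linear sequence: 8 steps (1 to 14).

**Steps most likely to fail**

Step 6 (Mitsunobu inversion on the dienyl carbinol). What may go wrong: the activated C3 oxygen of 10 is lost by elimination of the C2 hydrogen or by ionisation, and the ring aromatises; chloroacetate may also enter at C5 by SN2′ attack. Fallback: the route leaves at 7 and returns at 12, with the oxirane formed before the inversion. Epoxidation of 7 (mCPBA, NaHCO3, CH2Cl2, 0 °C) should occur on the α face, opposite both the C2 benzoate and the C3 silyl ether, and give the epoxy silyl ether [(1S,2S,3S,6S)-2-(benzoyloxy)-3-{[(2,3-dimethylbutan-2-yl)dimethylsilyl]oxy}-7-oxabicyclo[4.1.0]hept-4-en-1-yl]methyl benzoate F1. Buffered fluoride (Bu4NF, AcOH, THF, 0 °C) should then free O3 to give the cis epoxy alcohol [(1S,2S,3S,6S)-2-(benzoyloxy)-3-hydroxy-7-oxabicyclo[4.1.0]hept-4-en-1-yl]methyl benzoate F2. Mitsunobu reaction of F2 with 9 (PPh3, DIAD, THF, 0 °C) inverts C3 on an ordinary cyclohex-2-enol, which has no path to an arene, and gives 12.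

Step 7 (peracid epoxidation of the trans diester). What may go wrong: poor site selectivity (oxygen transfer to C4=C5) or poor facial selectivity (attack on the β face of C1=C6). Fallback: the route leaves at 8 and returns at 12, with the epoxidation run on a cis diester in which both acyloxy groups shield the β face while the chloroacetate still deactivates C4=C5. Steglich esterification of 8 with 9 (DCC, DMAP, CH2Cl2, 0 °C) keeps the C3 configuration and gives the cis chloroacetate [(5S,6R)-6-(benzoyloxy)-5-(chloroacetoxy)cyclohexa-1,3-dien-1-yl]methyl benzoate F3. mCPBA (NaHCO3, CH2Cl2) should then give the α-oxirane [(1S,2S,3S,6S)-2-(benzoyloxy)-3-(chloroacetoxy)-7-oxabicyclo[4.1.0]hept-4-en-1-yl]methyl benzoate F4. DABCO in EtOH at rt removes the chloroacetate to give the cis epoxy alcohol F2 described under step 6, and its Mitsunobu reaction with 9 gives 12.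

Step 8 (dechloroacetylation beside a vinyl oxirane and two benzoates). What may go wrong: opening of the oxirane by the amine or by ethanol, or a base-induced shift of the C2 benzoyl group to O3. Fallback: the route leaves at 11 and returns at 14, with the acyl group exchanged for a silyl group before the oxirane exists. DABCO in EtOH converts 11 into the trans dienol [(5R,6R)-6-(benzoyloxy)-5-hydroxycyclohexa-1,3-dien-1-yl]methyl benzoate F5. Et3SiCl and imidazole in CH2Cl2 at 0 °C give the silyl ether [(5R,6R)-6-(benzoyloxy)-5-(triethylsilyloxy)cyclohexa-1,3-dien-1-yl]methyl benzoate F6. mCPBA (NaHCO3, CH2Cl2), again anti to the C2 benzoate, should give [(1S,2S,3R,6S)-2-(benzoyloxy)-3-(triethylsilyloxy)-7-oxabicyclo[4.1.0]hept-4-en-1-yl]methyl benzoate F7. Bu4NF buffered with AcOH (THF, 0 °C) then cleaves only the Si–O bond and releases 14.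

**Further compounds**

F1 | step 6 | [(1S,2S,3S,6S)-2-(benzoyloxy)-3-{[(2,3-dimethylbutan-2-yl)dimethylsilyl]oxy}-7-oxabicyclo[4.1.0]hept-4-en-1-yl]methyl benzoate | O=C(OC[C@]12O[C@H]1C=C[C@H](O[Si](C)(C)C(C)(C)C(C)C)[C@@H]2OC(=O)c1ccccc1)c1ccccc1
F2 | step 6 | [(1S,2S,3S,6S)-2-(benzoyloxy)-3-hydroxy-7-oxabicyclo[4.1.0]hept-4-en-1-yl]methyl benzoate | O=C(OC[C@]12O[C@H]1C=C[C@H](O)[C@@H]2OC(=O)c1ccccc1)c1ccccc1
F3 | step 7 | [(5S,6R)-6-(benzoyloxy)-5-(chloroacetoxy)cyclohexa-1,3-dien-1-yl]methyl benzoate | O=C(OCC1=CC=C[C@H](OC(=O)CCl)[C@@H]1OC(=O)c1ccccc1)c1ccccc1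
F4 | step 7 | [(1S,2S,3S,6S)-2-(benzoyloxy)-3-(chloroacetoxy)-7-oxabicyclo[4.1.0]hept-4-en-1-yl]methyl benzoate | O=C(OC[C@]12O[C@H]1C=C[C@H](OC(=O)CCl)[C@@H]2OC(=O)c1ccccc1)c1ccccc1
F5 | step 8 | [(5R,6R)-6-(benzoyloxy)-5-hydroxycyclohexa-1,3-dien-1-yl]methyl benzoate | O=C(OCC1=CC=C[C@@H](O)[C@@H]1OC(=O)c1ccccc1)c1ccccc1
F6 | step 8 | [(5R,6R)-6-(benzoyloxy)-5-(triethylsilyloxy)cyclohexa-1,3-dien-1-yl]methyl benzoate | O=C(OCC1=CC=C[C@@H](O[Si](CC)(CC)CC)[C@@H]1OC(=O)c1ccccc1)c1ccccc1
F7 | step 8 | [(1S,2S,3R,6S)-2-(benzoyloxy)-3-(triethylsilyloxy)-7-oxabicyclo[4.1.0]hept-4-en-1-yl]methyl benzoate | O=C(OC[C@]12O[C@H]1C=C[C@@H](O[Si](CC)(CC)CC)[C@@H]2OC(=O)c1ccccc1)c1ccccc1
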